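I began with a leftover. On paper, a one-to-one pairing with 0.60 equiv of coupling partner leaves starting material over, so I asked which concentration stands in which rate.

| flask | starting material | coupling partner | temperature | remark | time |
|---|---|---|---|---|---|
| delta | 1 M | 0.60 equiv | −5 °C | run made earlier |  |
| Thursday's | 0.50 M | 0.600 equiv | −5 °C |  | 20 h |
| Wednesday's | 0.50 M | 0.600 equiv | −35 °C |  | 20 h |
| Friday's | 0.50 M | 0.600 equiv | 25 °C |  | 20 h |
| Saturday's | 0.50 M | 0.600 equiv | 55 °C |  | 20 h |

delta run (percent of the starting material charged)

| time / h | target / % | side product A / % | side product B / % |
|---|---|---|---|
| 0.333 | 0.9 | 0.5 | 0.2 |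
| 0.667 | 0.4 | 0 | 0 |
| 1.50 | 1.9 | 0.6 | 1.2 |
| 4.00 | 5.2 | 1.0 | 3.5 |

(scatter of a reading: 0.5 percentage points)

- in percentages every species weighs as the starting material in it: one side product B counts as two
- the earlier runs do not show what temperature does; that part of a forecast is a guess

- the flask with the highest share of target in all that became target or side product A or side product B or over-reaction product ("all alike" if they lie within 1.5 percentage points) (Thursday's / Wednesday's / Friday's / Saturday's / all alike)
- share of target in all that became target or side product A or side product B or over-reaction product, Thursday's
- share of target in all that became target or side product A or side product B or over-reaction product, Wednesday's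
- share of target in all that became target or side product A or side product B or over-reaction product, Friday's
- share of target in all that became target or side product A or side product B or over-reaction product, Saturday's

I assumed that target forms at a rate set by [starting material][coupling partner], side product B by [starting material]², and side product A by [starting material]. Target per side product B then follows [coupling partner]/[starting material], and dilution cancels from that ratio. So I kept one number, the selectivity factor s: target per side product B, per equivalent of coupling partner, at one fixed temperature. The 4.00 h reading gave s = 2.48 equiv⁻¹.

Thursday's has the same equivalents and the same temperature, so I kept the target to side product B ratio. At half the concentration, side product A gains on that pair by a factor of 2.00. That gave 48.6% target, with over-reaction product uncounted because no reading lists it.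

The weak link was side product A, read as 1.0% with a scatter of 0.5 percentage points and then multiplied. I reforged it by summing the 1.50 h and 4.00 h readings, which gave 47.3%. I committed to that for Thursday's. The s reading holds at −5 °C, so it gave me no number for the other flasks.

The forecast gave 52% for Thursday's, 56% for Wednesday's, 47% for Friday's and 42% for Saturday's, and picked Wednesday's. Its words on temperature were “Temperature is pure guesswork”. For Thursday's it stood higher than my reckoning.

The flasks gave 47.2%, 75.0%, 0.101% and 0% in that order, and the best was Wednesday's.

    2 starting material → side product B (k = 2.60 × 10⁻⁵ M⁻¹ s⁻¹, Ea = 68.0 kJ mol⁻¹)
    starting material → side product A (k = 5.70 × 10⁻⁵ s⁻¹, Ea = 94.0 kJ mol⁻¹)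
    target → over-reaction product (k = 1.20 × 10⁻⁴ s⁻¹, Ea = 95.0 kJ mol⁻¹)
    starting material + coupling partner ⇌ target (K = 1.90 M⁻¹, k = 8.90 × 10⁻⁵ M⁻¹ s⁻¹, Ea = 56.0 kJ mol⁻¹, ΔH = −71.0 kJ mol⁻¹)
    (constants at 25 °C)

From the delta run's computed 55.9% at its last reading, changing the amount alone gave 50.4%, and changing to Saturday's temperature alone gave 0%. Thursday's ended with s = 2.80 equiv⁻¹ and Wednesday's with a larger s = 5.79 equiv⁻¹. Those two flasks share charges and time and differ in temperature, so my reading of 2.48 equiv⁻¹ belongs to −5 °C.

Take Wednesday's with 1.50 equiv of coupling partner. Wednesday's s gives 8.68 target per side product B. With both side products held at Wednesday's amounts, the share is 88.2%. That flask gave 88.3%, with 8.72 target per side product B.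

All runs were computed for an exercise; scatter was added.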